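**Retrosynthetic overview** (side-chain carbons numbered C1, benzylic, to C16)

1. Target ⇐ its bis(methoxymethyl) ether; both phenols are unmasked in the last step.
2. C8–C9 bond ⇐ proposed nickel-catalysed reductive coupling of an aryl-geranyl C8 allylic carbonate with a C9–C16 terminal epoxide that already carries C10 and C11.
3. Aryl–C1 bond ⇐ arylcopper plus geranyl bromide; the C8 oxygen comes from E-selective SeO2 oxidation of the terminal methyl.
4. C10/C11 ⇐ Sharpless epoxidation of nerol, then Payne rearrangement–hydrolysis (inversion at C2), which gives the syn-diol pattern of an E olefin; primary tosylate, then terminal epoxide.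
5. No ring is built: the benzene ring is bought as 2-bromo-6-methylphenol, and the oxiranes are only transient handles.

Assumption: the target is exactly the structure of the given SMILES, 2-[(2E,6E,10R,11R)-10,11-dihydroxy-3,7,11,15-tetramethylhexadeca-2,6,14-trien-1-yl]-6-methylbenzene-1,4-diol; 2-bromo-6-methylphenol, geranyl bromide and nerol are taken as catalogue materials.

**Route**

Step 1
Reactants: 1 2-bromo-6-methylphenol
Product: 2 2-bromo-6-methylcyclohexa-2,5-diene-1,4-dione
Conditions: (KSO3)2NO (2.5 equiv), KH2PO4, H2O/acetone, 20 °C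
Reagents that add atoms: Fremy's salt (potassium nitrosodisulfonate), [K+].[K+].[O]N(S(=O)(=O)[O-])S(=O)(=O)[O-]
Why: Teuber oxidation; the phenoxyl radical is trapped by a second equivalent of the nitroxyl at the free para position (both ortho positions are blocked) and collapses to the para-quinone, with no stereocentre involved.

Step 2
Reactants: 2 2-bromo-6-methylcyclohexa-2,5-diene-1,4-dione
Product: 3 2-bromo-6-methylbenzene-1,4-diol
Conditions: Na2S2O4 (3 equiv), H2O/EtOAc, 20 °C
Reagents that add atoms: none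
Why: Dithionite reduction of a quinone to its hydroquinone is fast and leaves the aryl bromide alone.

Step 3
Reactants: 3 2-bromo-6-methylbenzene-1,4-diol
Product: 4 1-bromo-2,5-bis(methoxymethoxy)-3-methylbenzene
Conditions: NaH (2.5 equiv), MOMCl (2.5 equiv), DMF, 0 → 20 °C, argon
Reagents that add atoms: chloromethyl methyl ether (MOMCl), COCCl
Why: Williamson etherification of both phenoxides; the MOM ethers survive organolithium, SeO2, base and nickel/manganese, and leave under mild acid at the end.

Step 4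
Reactants: 4 1-bromo-2,5-bis(methoxymethoxy)-3-methylbenzene; 5 geranyl bromide [(2E)-1-bromo-3,7-dimethylocta-2,6-diene]
Product: 8 1-[(2E)-3,7-dimethylocta-2,6-dien-1-yl]-2,5-bis(methoxymethoxy)-3-methylbenzene, via aryllithium 6 (not isolated), via arylcopper 7 (not isolated)
Conditions: n-BuLi (1.05 equiv), THF, −78 °C; CuBr·SMe2 (1.0 equiv), −78 → −40 °C; then 5 (1.2 equiv), −78 → 0 °C
Reagents that add atoms: none
Why: Bromine–lithium exchange, transmetalation to the arylcopper and SN2 displacement at the primary allylic carbon give the linear geranyl arene with the 2E olefin unchanged; no stereocentre is formed.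

Step 5
Reactants: 8 1-[(2E)-3,7-dimethylocta-2,6-dien-1-yl]-2,5-bis(methoxymethoxy)-3-methylbenzene
Product: 9 (2E,6E)-8-[2,5-bis(methoxymethoxy)-3-methylphenyl]-2,6-dimethylocta-2,6-dien-1-ol
Conditions: SeO2 (0.3 equiv), salicylic acid (0.1 equiv), t-BuOOH (70% aq., 3.5 equiv), CH2Cl2, 0 → 20 °C
Reagents that add atoms: tert-butyl hydroperoxide, CC(C)(C)OO
Why: Riley allylic oxidation (ene reaction, then [2,3]-sigmatropic shift) in its catalytic form hydroxylates the E-methyl of the terminal, most accessible trisubstituted olefin, giving the 6E allylic alcohol at side-chain C8.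

Step 6
Reactants: 9 (2E,6E)-8-[2,5-bis(methoxymethoxy)-3-methylphenyl]-2,6-dimethylocta-2,6-dien-1-ol
Product: 10 (2E,6E)-8-[2,5-bis(methoxymethoxy)-3-methylphenyl]-2,6-dimethylocta-2,6-dien-1-yl methyl carbonate
Conditions: ClCO2Me (1.5 equiv), pyridine (3 equiv), DMAP (5 mol%), CH2Cl2, 0 °C
Reagents that add atoms: methyl chloroformate, COC(=O)Cl
Why: Simple acylation turns the primary allylic alcohol into an allylic electrophile that low-valent nickel can ionise.

Step 7
Reactants: 11 nerol [(2Z)-3,7-dimethylocta-2,6-dien-1-ol]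
Product: 12 [(2S,3R)-3-methyl-3-(4-methylpent-3-en-1-yl)oxiran-2-yl]methanol
Conditions: Ti(OiPr)4 (10 mol%), L-(+)-diethyl tartrate (12 mol%), t-BuOOH (2.0 equiv, anhydrous), 4 Å MS, CH2Cl2, −20 °C
Reagents that add atoms: tert-butyl hydroperoxide, CC(C)(C)OO
Why: Sharpless asymmetric epoxidation; the L-(+)-tartrate–titanium catalyst delivers oxygen to the allylic-alcohol face that gives the 2S epoxy alcohol, so the Z olefin gives (2S,3R)-12 (about 90% ee or better), which fixes the later C11 centre, while the isolated olefin is untouched.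

Step 8
Reactants: 12 [(2S,3R)-3-methyl-3-(4-methylpent-3-en-1-yl)oxiran-2-yl]methanol
Product: 14 (2R,3R)-3,7-dimethyloct-6-ene-1,2,3-triol, via terminal epoxy alcohol 13 (not isolated)
Conditions: NaOH (0.5 M aq.), t-BuOH, 75 °C
Reagents that add atoms: water, O
Why: Payne rearrangement–hydrolysis; the C1 alkoxide opens the oxirane at C2 with inversion (the C3–O bond is untouched) and hydroxide then opens the terminal epoxide at CH2, so the triol has the 2R,3R configuration needed for C10/C11.

Step 9
Reactants: 14 (2R,3R)-3,7-dimethyloct-6-ene-1,2,3-triol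
Product: 15 (2R,3R)-2,3-dihydroxy-3,7-dimethyloct-6-en-1-yl 4-methylbenzenesulfonate
Conditions: TsCl (1.05 equiv), Et3N (1.5 equiv), Bu2SnO (2 mol%), CH2Cl2, 0 → 20 °C
Reagents that add atoms: 4-toluenesulfonyl chloride, Cc1ccc(cc1)S(=O)(=O)Cl
Why: Stannylene-acetal-catalysed sulfonylation is selective for the primary hydroxyl of a 1,2-diol, leaving the secondary and tertiary hydroxyls free.

Step 10
Reactants: 15 (2R,3R)-2,3-dihydroxy-3,7-dimethyloct-6-en-1-yl 4-methylbenzenesulfonate
Product: 13 (2R)-6-methyl-2-[(2R)-oxiran-2-yl]hept-5-en-2-ol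
Conditions: K2CO3 (1.2 equiv), MeOH, 0 °C, 30 min; pH 7 buffer
Reagents that add atoms: none
Why: Intramolecular Williamson closure (3-exo-tet) by the C2 oxygen on the primary tosylate gives the terminal epoxide without touching either C–O stereocentre; the low temperature and short time are meant to keep Payne return to 12 small.

Step 11
Reactants: 10 (2E,6E)-8-[2,5-bis(methoxymethoxy)-3-methylphenyl]-2,6-dimethylocta-2,6-dien-1-yl methyl carbonate; 13 (2R)-6-methyl-2-[(2R)-oxiran-2-yl]hept-5-en-2-ol
Product: 17 1-[(2E,6E,10R,11R)-10,11-dihydroxy-3,7,11,15-tetramethylhexadeca-2,6,14-trien-1-yl]-2,5-bis(methoxymethoxy)-3-methylbenzene, via iodohydrin 16 (not isolated)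
Conditions: NiCl2(MeOCH2CH2OMe) (10 mol%), 4,4′,4″-tri-tert-butyl-2,2′:6′,2″-terpyridine (12 mol%), NaI (25 mol%), Et3N·HCl (2.0 equiv), Mn powder (3 equiv), DMPU, 25 °C; 10 added over 4 h to 13 (1.5 equiv)
Reagents that add atoms: none
Why: Proposed new method: a nickel-catalysed reductive cross-electrophile coupling in which a terminal epoxide, not an alkyl halide, is the sp3 partner of an allylic carbonate; Et3NH+ and iodide open 13 reversibly at its unhindered CH2 to iodohydrin 16, low-valent nickel–terpyridine abstracts the iodine atom to give the primary C9 radical and separately ionises 10 to the syn (E-derived) 2-methylallyl–nickel, radical capture and C(sp3)–C(sp3) reductive elimination at the less substituted allyl terminus form the C8–C9 bond with the 6E olefin kept, and Mn returns nickel to its low-valent state; the radical sits on C9, so the C10 and C11 stereocentres of 13 are carried over unchanged and no new stereocentre arises; the closest known reaction types are the nickel-catalysed reductive allylation of alkyl halides with allylic carbonates or acetates and the nickel/iodide co-catalysed reductive arylation of terminal epoxides through iodohydrins, and an epoxide has not been joined to an allylic electrophile in this way.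

Step 12
Reactants: 17 1-[(2E,6E,10R,11R)-10,11-dihydroxy-3,7,11,15-tetramethylhexadeca-2,6,14-trien-1-yl]-2,5-bis(methoxymethoxy)-3-methylbenzene
Product: 18 2-[(2E,6E,10R,11R)-10,11-dihydroxy-3,7,11,15-tetramethylhexadeca-2,6,14-trien-1-yl]-6-methylbenzene-1,4-diol
Conditions: HCl (0.3 M in degassed MeOH), argon, 0 → 20 °C
Reagents that add atoms: none
Why: Acid-catalysed acetal exchange with methanol removes both MOM groups as dimethoxymethane under conditions intended to be too mild to ionise the tertiary alcohol or cyclise the trisubstituted olefins; the stereocentres are untouched.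

**Compound list**

1 | 2-bromo-6-methylphenol | Cc1cccc(Br)c1O | starting material
2 | 2-bromo-6-methylcyclohexa-2,5-diene-1,4-dione | CC1=CC(=O)C=C(Br)C1=O | intermediate
3 | 2-bromo-6-methylbenzene-1,4-diol | Cc1cc(O)cc(Br)c1O | intermediate
4 | 1-bromo-2,5-bis(methoxymethoxy)-3-methylbenzene | COCOc1cc(C)c(OCOC)c(Br)c1 | intermediate
5 | geranyl bromide [(2E)-1-bromo-3,7-dimethylocta-2,6-diene] | CC(C)=CCC/C(C)=C/CBr | starting material
6 | [2,5-bis(methoxymethoxy)-3-methylphenyl]lithium | [Li]c1cc(OCOC)cc(C)c1OCOC | intermediate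
7 | [2,5-bis(methoxymethoxy)-3-methylphenyl]copper | [Cu]c1cc(OCOC)cc(C)c1OCOC | intermediate
8 | 1-[(2E)-3,7-dimethylocta-2,6-dien-1-yl]-2,5-bis(methoxymethoxy)-3-methylbenzene | CC(C)=CCC/C(C)=C/Cc1cc(OCOC)cc(C)c1OCOC | intermediate
9 | (2E,6E)-8-[2,5-bis(methoxymethoxy)-3-methylphenyl]-2,6-dimethylocta-2,6-dien-1-ol | OC/C(C)=C/CC/C(C)=C/Cc1cc(OCOC)cc(C)c1OCOC | intermediate
10 | (2E,6E)-8-[2,5-bis(methoxymethoxy)-3-methylphenyl]-2,6-dimethylocta-2,6-dien-1-yl methyl carbonate | COC(=O)OC/C(C)=C/CC/C(C)=C/Cc1cc(OCOC)cc(C)c1OCOC | intermediate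
11 | nerol [(2Z)-3,7-dimethylocta-2,6-dien-1-ol] | CC(C)=CCC/C(C)=C\CO | starting material
12 | [(2S,3R)-3-methyl-3-(4-methylpent-3-en-1-yl)oxiran-2-yl]methanol | CC(C)=CCC[C@@](C)(O1)[C@@H]1CO | intermediate
13 | (2R)-6-methyl-2-[(2R)-oxiran-2-yl]hept-5-en-2-ol | CC(C)=CCC[C@@](C)(O)[C@H]1CO1 | intermediate
14 | (2R,3R)-3,7-dimethyloct-6-ene-1,2,3-triol | CC(C)=CCC[C@@](C)(O)[C@H](O)CO | intermediate
15 | (2R,3R)-2,3-dihydroxy-3,7-dimethyloct-6-en-1-yl 4-methylbenzenesulfonate | CC(C)=CCC[C@@](C)(O)[C@H](O)COS(=O)(=O)c1ccc(C)cc1 | intermediate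
16 | (2S,3R)-1-iodo-3,7-dimethyloct-6-ene-2,3-diol | CC(C)=CCC[C@@](C)(O)[C@H](O)CI | intermediate
17 | 1-[(2E,6E,10R,11R)-10,11-dihydroxy-3,7,11,15-tetramethylhexadeca-2,6,14-trien-1-yl]-2,5-bis(methoxymethoxy)-3-methylbenzene | CC(C)=CCC[C@@](C)(O)[C@H](O)CC/C(C)=C/CC/C(C)=C/Cc1cc(OCOC)cc(C)c1OCOC | intermediate
18 | 2-[(2E,6E,10R,11R)-10,11-dihydroxy-3,7,11,15-tetramethylhexadeca-2,6,14-trien-1-yl]-6-methylbenzene-1,4-diol | CC(C)=CCC[C@@](C)(O)[C@H](O)CC/C(C)=C/CC/C(C)=C/Cc1cc(O)cc(C)c1O | target

**Step count**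

Total step count: 12.
Longest linear sequence: 8 steps (steps 1–6, 11 and 12, from 2-bromo-6-methylphenol); the epoxide branch (steps 7–10) joins at step 11.

**Three steps most likely to fail**

Step 11 (the proposed coupling). The likely failures are homocoupling of 10 to a 1,5-diene, 6-exo cyclisation of the C9 radical onto the C14 olefin, and partial loss of the 6E geometry. The fallback uses known chemistry, sets out from 9 and 13 and comes back to the route at 17. Alcohol 9 is brominated (CBr4, PPh3, CH2Cl2, 0 °C) to 1-[(2E,6E)-8-bromo-3,7-dimethylocta-2,6-dien-1-yl]-2,5-bis(methoxymethoxy)-3-methylbenzene F1, which with PhSO2Na in DMF at 20 °C gives 1-[(2E,6E)-3,7-dimethyl-8-(phenylsulfonyl)octa-2,6-dien-1-yl]-2,5-bis(methoxymethoxy)-3-methylbenzene F2. Epoxide 13 is silylated on the tertiary hydroxyl (Et3SiOTf, 2,6-lutidine, CH2Cl2, −78 °C) to triethyl({(2R)-6-methyl-2-[(2R)-oxiran-2-yl]hept-5-en-2-yl}oxy)silane F3. The lithium carbanion of F2 (n-BuLi, THF, −78 °C) opens F3 at its CH2 (BF3·OEt2, −78 °C) to give 1-[(2E,6E,10R,11R)-10-hydroxy-3,7,11,15-tetramethyl-8-(phenylsulfonyl)-11-(triethylsilyloxy)hexadeca-2,6,14-trien-1-yl]-2,5-bis(methoxymethoxy)-3-methylbenzene F4 (both C8 epimers). Palladium-catalysed hydride desulfonylation (PdCl2(Ph2PCH2CH2CH2PPh2) 5 mol%, LiBHEt3, THF, 0 °C) then gives 1-[(2E,6E,10R,11R)-10-hydroxy-3,7,11,15-tetramethyl-11-(triethylsilyloxy)hexadeca-2,6,14-trien-1-yl]-2,5-bis(methoxymethoxy)-3-methylbenzene F5, and Bu4NF (THF, 20 °C) gives 17. The weak point of this fallback is that any olefin-position isomer from the desulfonylation must be removed by chromatography.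

Step 5 (SeO2 oxidation). The likely failures are competing oxidation at the inner olefin, over-oxidation to the enal and a modest yield. The fallback sets out from 8 and comes back at 9. Cross-metathesis of 8 with methacrolein (5 equiv, second-generation Hoveyda–Grubbs catalyst 5 mol%, CH2Cl2, 40 °C) exchanges the terminal isopropylidene for the E-enal (2E,6E)-8-[2,5-bis(methoxymethoxy)-3-methylphenyl]-2,6-dimethylocta-2,6-dienal F6. 1,2-Reduction (NaBH4, CeCl3·7H2O, MeOH, 0 °C) then gives 9.

Step 10 (epoxide closure). The likely failure is base-induced Payne return of 13 to the more stable 12. The fallback sets out from 15 and comes back at 17, and avoids the epoxide and all base. Finkelstein exchange of 15 (NaI, acetone, 55 °C) gives iodohydrin 16 as an isolated compound. It is used in place of 13 in step 11 with the same nickel/terpyridine/Mn system, but without NaI and Et3N·HCl, and gives 17. This fallback makes no compound outside the list (none F0).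

**Further compounds**

F1 | step 11 | 1-[(2E,6E)-8-bromo-3,7-dimethylocta-2,6-dien-1-yl]-2,5-bis(methoxymethoxy)-3-methylbenzene | BrC/C(C)=C/CC/C(C)=C/Cc1cc(OCOC)cc(C)c1OCOC
F2 | step 11 | 1-[(2E,6E)-3,7-dimethyl-8-(phenylsulfonyl)octa-2,6-dien-1-yl]-2,5-bis(methoxymethoxy)-3-methylbenzene | O=S(=O)(C/C(C)=C/CC/C(C)=C/Cc1cc(OCOC)cc(C)c1OCOC)c1ccccc1
F3 | step 11 | triethyl({(2R)-6-methyl-2-[(2R)-oxiran-2-yl]hept-5-en-2-yl}oxy)silane | CC(C)=CCC[C@@](C)(O[Si](CC)(CC)CC)[C@H]1CO1
F4 | step 11 | 1-[(2E,6E,10R,11R)-10-hydroxy-3,7,11,15-tetramethyl-8-(phenylsulfonyl)-11-(triethylsilyloxy)hexadeca-2,6,14-trien-1-yl]-2,5-bis(methoxymethoxy)-3-methylbenzene | CC(C)=CCC[C@@](C)(O[Si](CC)(CC)CC)[C@H](O)CC(/C(C)=C/CC/C(C)=C/Cc1cc(OCOC)cc(C)c1OCOC)S(=O)(=O)c1ccccc1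
F5 | step 11 | 1-[(2E,6E,10R,11R)-10-hydroxy-3,7,11,15-tetramethyl-11-(triethylsilyloxy)hexadeca-2,6,14-trien-1-yl]-2,5-bis(methoxymethoxy)-3-methylbenzene | CC(C)=CCC[C@@](C)(O[Si](CC)(CC)CC)[C@H](O)CC/C(C)=C/CC/C(C)=C/Cc1cc(OCOC)cc(C)c1OCOC
F6 | step 5 | (2E,6E)-8-[2,5-bis(methoxymethoxy)-3-methylphenyl]-2,6-dimethylocta-2,6-dienal | O=C/C(C)=C/CC/C(C)=C/Cc1cc(OCOC)cc(C)c1OCOC
F0 | step 10 | none | none
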